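## The problem

Target 22 is a (3R)-isoflavan: a chroman (ring A fused to the pyran ring C) with 5-OMe and 7-OH that carries ring B (2'-OH, 3'-prenyl, 4'-OMe) at C3. Its only stereocentre, C3, is a tertiary benzylic C–H with no neighbouring stereocentre to relay from, so it must be set by a catalyst or reagent and then carried through steps that neither deprotonate nor ionise that position. The skeleton is a 1,2-diarylpropane closed by an aryl alkyl ether, and both aryl carbons that join it are crowded: C4a lies between the oxygen-bearing carbons C5 and C8a, and C1' has the 2'-oxygen beside it. The prenyl group rules out hydrogenation, hydrogenolysis, peracids once it is present, and strong protic acid; the 2'-OH next to it would add across the alkene under acid to give a dimethylchroman. The oxygens at C8a and C2' can both reach C2 (six-membered pyran against five-membered dihydrofuran), so they must be told apart before ring C is closed. The position of the prenyl group between OH and OMe on ring B has to follow from the way that ring is made, not from a late substitution. The feature that opens the key step is the C3–C4 unit: C4 bears ring A and C3 bears ring B, which is a vinyl group diarylated across its double bond by two different aryl groups, and the third substituent on C3 (C2) is a single carbon into which a C–B bond can be converted.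

## Retrosynthesis

**22 from 21.** No skeletal bond is cut; only the two acetal C–O bonds at O7 and O2' are. Methoxymethyl is chosen for both because the 2'-oxygen must later sit ortho to an aryllithium: a silyl ether there would migrate to carbon, and a benzyl ether could not be removed beside the prenyl group. Precursor 21 has no free phenol and is otherwise the complete isoflavan. The forward step must cleave two acetals faster than the liberated 2'-OH adds to the prenyl alkene.

**21 from 20.** The O1–C2 bond is cut. The neighbouring cut, O1–C8a, would need a halide at C8a and a metal-catalysed etherification on an electron-rich ring. Closure at the primary carbon C2 by a Mitsunobu reaction is milder and cannot touch C3. Diol 20 is acyclic and has exactly one free phenol, at C8a. This asks that the C8a oxygen was masked differently (pivalate) from the 2'-oxygen (acetal), so that only the pyran can form.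

**20 from 18 and 16.** The C2–C3 bond is cut, C2 being inserted into a C3–B bond. A one-carbon Matteson homologation followed by oxidation is preferred to carrying C2 in from the start, because a boron on C3 is exactly what a metallate shift delivers. Boronate 16 is one carbon simpler than 18 and has the stereocentre in place. The forward steps must insert the carbon with retention at C3 and tolerate the aryl pivalate; the alkaline oxidation then removes the pivalate in the same pot, giving 20 from 18.

**16 from 6, 13 and 12.** Two bonds are cut, C3–C1' and C4–C4a, on either side of the vinyl unit of 13. The neighbouring cuts were weighed. Cutting C3–C4 alone (enolate alkylation) needs a stoichiometric auxiliary and a labile trioxygenated benzylic electrophile. Making C3 by hydrogenation of a C3–C4 alkene is closed by the prenyl group. The conjunctive coupling joins three pieces of roughly equal size and sets C3 catalytically in the same event. The forward reaction must work with a triflate (12) substituted at both ortho positions and a migrating aryl (from 6) substituted at one.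

**6 from 5, 4, 3, 1 and 2.** The C3'–prenyl bond is cut by a Claisen rearrangement, and behind it the aryl ether O–C bond to the dimethylpropargyl unit of 2. Direct prenylation or late bromination would give regioisomers and attack the alkene. In 1 the bromine is already para to OMe and blocks one ortho position, so the allyl group can only arrive between OH and OMe. Phenol 5 then needs only the acetal to become 6.

**12 from 11, 9, 8 and 7.** The aryl C–O bond of the triflate at the future C4a is traced back to the formyl carbon of 7 through a Baeyer–Villiger (Dakin-type) oxidation. The 1,2,3,5-oxygenation pattern is thus inherited from a benzaldehyde whose two hydroxyls differ (one chelated, one free). Halogenation of a phloroglucinol ether would not distinguish the three ring positions. The forward sequence must keep the pivalate on the C8a oxygen while the neighbouring phenol is freed and sulfonylated.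

## Roads not taken

Alternative 1: Ring B is built instead of being brought in. The cut runs through C1'–C2', C2'–C3' and C4'–C5', leaving the chroman-3-yl unsaturated diazoketone A2, which already holds C3, and the prenylated methoxyalkyne A3. In the forward step, irradiation of A2 triggers a Wolff rearrangement and the ketene so formed adds A3 in a [2+2] reaction. Four-electron ring opening, six-electron closure and tautomerisation (Danheiser benzannulation) then give silyl ether A1, one desilylation away from 22.
- Merits: the OH/prenyl/OMe pattern follows from the polarity of A3 and cannot come out wrong, and the 2'-OH is formed free. The last step uses fluoride, not acid, beside the prenylphenol. In this respect the road is better than the chosen one, which must cleave an acetal next to the prenyl group (step 13).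
- Weak points: C3 has to be set beforehand in a separate asymmetric step. In A2 it sits γ to the enone carbonyl, where dienolisation can erode it. A2 needs a diazo transfer and a photochemical step, A3 is a sensitive alkoxyalkyne, and the sequence is linear from ring A onward.
- Comparison: the chosen plan sets against this a convergent assembly in which the event that joins the pieces also creates the stereocentre.

Alternative 2: Ring C is cut at C4–C4a, C8a–O1 and O1–C2, leaving the ortho-silylaryl triflate A6 as aryne source and the 2-arylacrolein A5. In the forward step, fluoride releases the aryne from A6 and the aldehyde oxygen of A5 adds to it. Ring opening of the four-membered adduct and a six-electron electrocyclisation then give isoflav-3-ene A4.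
- Merits: three bonds and ring C form in one operation from two simple partners. The methoxy group next to the aryne directs oxygen to the remote aryne carbon. For ring construction this is more step-economical than the coupling plus Mitsunobu closure of the chosen plan.
- Weak points: A4 is achiral, so C3 needs a separate asymmetric hydrogenation. The prenyl group cannot be present during that hydrogenation or during hydrogenolysis of the benzyl ether, so A4 lacks it. It would have to be introduced afterwards at C3' by directed metalation, with the 7-OH protected again. A5 polymerises easily and A6 takes several steps.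
- Comparison: the chosen plan carries the prenyl group from the start and needs no alkene reduction. Against the shorter ring construction it sets a shorter and safer endgame.

Alternative 3: The cut is again O1–C2, but in a precursor where C2 and one extra carbon are the two CH2–O arms of an oxetane, phenol A8. In the forward step a chiral phosphoric acid activates the oxetane of A8 and the ring A phenol opens one of the two enantiotopic C–O bonds. This closes the pyran and gives the 3-(hydroxymethyl)chroman A7, in which C3 is a quaternary stereocentre. Oxidation of the CH2OH group of A7 to CHO and decarbonylation with RhCl(PPh3)3, which proceeds with retention, would then reveal C3–H.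
- Merits: ring closure and stereocontrol occur in one mild organocatalytic step on a prochiral substrate, with no hindered cross-coupling and no organolithium. In these respects it is gentler than the chosen key step.
- Weak points: A8 has a quaternary carbon between the hindered ring B and the ring A benzyl group and needs a long linear preparation. The hydroxymethyl carbon of A7, which carries the stereochemical information, must be removed again in two steps. The second is a high-temperature decarbonylation of a neopentyl-type aldehyde in the presence of the prenyl alkene, which invites isomerisation and hydroacylation.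
- Comparison: the chosen plan adds the missing carbon (step 10) where this road excises a surplus one from A7, and it builds its precursors in two short parallel branches.

Key step: step 9

Remark on the chemistry: the sense of induction of the catalyst formed from Pd(OAc)2 and the MandyPhos ligand is assumed by analogy with simpler aryl partners; both ligand enantiomers are available, and the one that gives the (R)-boronate 16 is used.
Remark on the chemistry: 2,4-dihydroxy-6-methoxybenzaldehyde 7 is taken as a purchasable catalogue compound.

## Route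

Step 1
Reactants: 1 2-bromo-5-methoxyphenol; 2 3-chloro-3-methylbut-1-yne
Product: 3 1-bromo-4-methoxy-2-[(2-methylbut-3-yn-2-yl)oxy]benzene
Conditions: DBU, CuCl2·2H2O (cat.), MeCN, 0 °C to rt
Reagents that add atoms: none
Why: CuCl2-catalysed O-alkylation of a phenol with a tertiary propargylic chloride, which ionises with the help of a copper acetylide and so avoids the slow direct substitution at a tertiary carbon; no stereocentre is formed.

Step 2
Reactants: 3 1-bromo-4-methoxy-2-[(2-methylbut-3-yn-2-yl)oxy]benzene
Product: 4 1-bromo-4-methoxy-2-[(2-methylbut-3-en-2-yl)oxy]benzene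
Conditions: H2 (1 atm), Pd/CaCO3 poisoned with Pb(OAc)2, quinoline, EtOAc, rt
Reagents that add atoms: none
Why: Lindlar semihydrogenation of a terminal alkyne to the alkene; the poisoned catalyst should leave the aryl bromide and the new alkene untouched.

Step 3
Reactants: 4 1-bromo-4-methoxy-2-[(2-methylbut-3-en-2-yl)oxy]benzene
Product: 5 6-bromo-3-methoxy-2-(3-methylbut-2-en-1-yl)phenol
Conditions: N,N-diethylaniline, 120 °C
Reagents that add atoms: none
Why: Aromatic Claisen rearrangement ([3,3] shift with allyl inversion, then tautomerisation), accelerated by the geminal methyl groups; bromine blocks one ortho carbon, so the prenyl group should arrive at the carbon between the phenol oxygen and OMe.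

Step 4
Reactants: 5 6-bromo-3-methoxy-2-(3-methylbut-2-en-1-yl)phenol
Product: 6 1-bromo-4-methoxy-2-(methoxymethoxy)-3-(3-methylbut-2-en-1-yl)benzene
Conditions: NaH, MOMCl, DMF, 0 °C to rt
Reagents that add atoms: chloromethyl methyl ether, COCCl
Why: Williamson-type O-alkylation of the hindered phenoxide; the acetal is inert to organolithiums and will stabilise the neighbouring aryllithium by chelation.

Step 5
Reactants: 7 2,4-dihydroxy-6-methoxybenzaldehyde
Product: 8 2-hydroxy-6-methoxy-4-(methoxymethoxy)benzaldehyde
Conditions: MOMCl (1.05 equiv), i-Pr2NEt, CH2Cl2, 0 °C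
Reagents that add atoms: chloromethyl methyl ether, COCCl
Why: Selective O-alkylation; the 2-OH is held in a hydrogen bond to the aldehyde, so the more acidic and unhindered 4-OH should react first.

Step 6
Reactants: 8 2-hydroxy-6-methoxy-4-(methoxymethoxy)benzaldehyde
Product: 9 2-formyl-3-methoxy-5-(methoxymethoxy)phenyl 2,2-dimethylpropanoate
Conditions: PivCl, Et3N, DMAP (cat.), CH2Cl2, 0 °C to rt
Reagents that add atoms: pivaloyl chloride, CC(C)(C)C(Cl)=O
Why: DMAP-catalysed acylation of the chelated phenol; the pivalate marks the future C8a oxygen as different from all acetal-protected oxygens.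

Step 7
Reactants: 9 2-formyl-3-methoxy-5-(methoxymethoxy)phenyl 2,2-dimethylpropanoate
Product: 11 2-hydroxy-3-methoxy-5-(methoxymethoxy)phenyl 2,2-dimethylpropanoate, via aryl formate 10 (not isolated)
Conditions: mCPBA, CH2Cl2, 0 °C to rt; then Et3N, MeOH, 0 °C
Reagents that add atoms: 3-chloroperbenzoic acid, OOC(=O)c1cccc(Cl)c1
Why: Baeyer–Villiger (Dakin-type) oxidation in which the electron-rich aryl group migrates in preference to hydrogen; the aryl formate 10 is methanolysed far faster than the hindered pivalate, and the step is placed before any alkene is present.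

Step 8
Reactants: 11 2-hydroxy-3-methoxy-5-(methoxymethoxy)phenyl 2,2-dimethylpropanoate
Product: 12 3-methoxy-5-(methoxymethoxy)-2-[(trifluoromethanesulfonyl)oxy]phenyl 2,2-dimethylpropanoate
Conditions: Tf2O, pyridine, CH2Cl2, −20 to 0 °C
Reagents that add atoms: trifluoromethanesulfonic anhydride, O=S(=O)(OS(=O)(=O)C(F)(F)F)C(F)(F)F
Why: O-sulfonylation of the phenol; low temperature and a weak base keep the neighbouring pivaloyl group from migrating before the oxygen is capped.

Step 9
Reactants: 6 1-bromo-4-methoxy-2-(methoxymethoxy)-3-(3-methylbut-2-en-1-yl)benzene; 13 2-ethenyl-4,4,5,5-tetramethyl-1,3,2-dioxaborolane; 12 3-methoxy-5-(methoxymethoxy)-2-[(trifluoromethanesulfonyl)oxy]phenyl 2,2-dimethylpropanoate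
Product: 16 3-methoxy-5-(methoxymethoxy)-2-{(2R)-2-[4-methoxy-2-(methoxymethoxy)-3-(3-methylbut-2-en-1-yl)phenyl]-2-(4,4,5,5-tetramethyl-1,3,2-dioxaborolan-2-yl)ethyl}phenyl 2,2-dimethylpropanoate, via aryllithium 14 (not isolated), via lithium vinylborate complex 15 (not isolated)
Conditions: n-BuLi, THF, −78 °C; 13, −78 °C to rt; evaporate; then 12, Pd(OAc)2 (3 mol%), MandyPhos [1,1'-bis{bis(4-methoxy-3,5-dimethylphenyl)phosphino}-2,2'-bis{α-(dimethylamino)benzyl}ferrocene, single enantiomer] (3.6 mol%), THF, 60 °C
Reagents that add atoms: none
Why: Bromine–lithium exchange gives aryllithium 14, which adds to the boron of 13 to form the tetracoordinate vinylborate 15; the 1-bromobutane formed is volatile and leaves with the solvent, so no bromide salt enters the catalysis. Oxidative addition of triflate 12 to zerovalent palladium gives a cationic arylpalladium triflate (divalent palladium) that binds the alkene of 15. Coordination triggers the 1,2-metallate shift: the ring B aryl group moves from boron to the α-carbon anti to palladium while palladium bonds to the terminal carbon, which forms C3–C1' and the stereocentre, and reductive elimination then forms C4–C4a and returns zerovalent palladium. No ring is closed in this step. The closest known reaction type is the enantioselective conjunctive cross-coupling of vinylboron pinacol ate complexes with aryl triflates and aryl migrating groups; the present case adds a second ortho substituent on the triflate and one on the migrating aryl. The configuration at C3 is controlled by the chiral bisphosphine on palladium, which selects the alkene face for the anti migration. The step needs the metallate shift to outrun direct transmetalation (transfer of vinyl or aryl to palladium) and β-hydride elimination: the weakly coordinating triflate keeps palladium cationic and alkene-binding, the pinacol ligand disfavours transmetalation, and the electron-withdrawing pivalate eases oxidative addition of an otherwise electron-rich triflate.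

Step 10
Reactants: 16 3-methoxy-5-(methoxymethoxy)-2-{(2R)-2-[4-methoxy-2-(methoxymethoxy)-3-(3-methylbut-2-en-1-yl)phenyl]-2-(4,4,5,5-tetramethyl-1,3,2-dioxaborolan-2-yl)ethyl}phenyl 2,2-dimethylpropanoate
Product: 18 3-methoxy-5-(methoxymethoxy)-2-{(2R)-2-[4-methoxy-2-(methoxymethoxy)-3-(3-methylbut-2-en-1-yl)phenyl]-3-(4,4,5,5-tetramethyl-1,3,2-dioxaborolan-2-yl)propyl}phenyl 2,2-dimethylpropanoate, via lithium chloromethylborate complex 17 (not isolated)
Conditions: ICH2Cl, n-BuLi, THF, −78 °C to rt
Reagents that add atoms: chloroiodomethane, ClCI
Why: Matteson homologation: chloromethyllithium, made in the flask by fast iodine–lithium exchange, adds to boron to give 17, and on warming the benzylic carbon shifts from boron to the CH2 with loss of chloride; the migrating carbon keeps its configuration, so C3 is carried over unchanged.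

Step 11
Reactants: 18 3-methoxy-5-(methoxymethoxy)-2-{(2R)-2-[4-methoxy-2-(methoxymethoxy)-3-(3-methylbut-2-en-1-yl)phenyl]-3-(4,4,5,5-tetramethyl-1,3,2-dioxaborolan-2-yl)propyl}phenyl 2,2-dimethylpropanoate
Product: 20 2-{(2R)-3-hydroxy-2-[4-methoxy-2-(methoxymethoxy)-3-(3-methylbut-2-en-1-yl)phenyl]propyl}-3-methoxy-5-(methoxymethoxy)phenol, via primary alcohol pivalate 19 (not isolated)
Conditions: H2O2 (30% aq), NaOH (2 M aq), THF/MeOH, 0 °C to rt
Reagents that add atoms: hydrogen peroxide, OO
Why: Alkaline peroxide oxidation of the primary C–B bond (boron-to-oxygen 1,2-shift) gives alcohol 19, and the same hydroperoxide/hydroxide medium cleaves the aryl ester by acyl substitution; the unactivated prenyl alkene, the acetals and C3 are not affected.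

Step 12
Reactants: 20 2-{(2R)-3-hydroxy-2-[4-methoxy-2-(methoxymethoxy)-3-(3-methylbut-2-en-1-yl)phenyl]propyl}-3-methoxy-5-(methoxymethoxy)phenol
Product: 21 (3R)-5-methoxy-7-(methoxymethoxy)-3-[4-methoxy-2-(methoxymethoxy)-3-(3-methylbut-2-en-1-yl)phenyl]-3,4-dihydro-2H-chromene
Conditions: PPh3, DIAD, THF, 0 °C to rt
Reagents that add atoms: none
Why: Intramolecular Mitsunobu etherification (6-exo-tet attack of the only free phenol, at C8a, on the activated primary carbon C2); the 2'-oxygen is blocked as its acetal, so the dihydrofuran cannot form, and C3 is not a reacting centre.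

Step 13
Reactants: 21 (3R)-5-methoxy-7-(methoxymethoxy)-3-[4-methoxy-2-(methoxymethoxy)-3-(3-methylbut-2-en-1-yl)phenyl]-3,4-dihydro-2H-chromene
Product: 22 (3R)-3-[2-hydroxy-4-methoxy-3-(3-methylbut-2-en-1-yl)phenyl]-5-methoxy-3,4-dihydro-2H-chromen-7-ol
Conditions: HCl (1.25 M in MeOH), 0 °C to rt
Reagents that add atoms: none
Why: Acid-catalysed acetal methanolysis of both methoxymethyl ethers; dilute acid at low temperature is chosen so that acetal exchange should be faster than addition of the liberated 2'-OH to the prenyl alkene.

## Compound list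

1 | 2-bromo-5-methoxyphenol | COc1ccc(Br)c(O)c1 | starting material
2 | 3-chloro-3-methylbut-1-yne | CC(C)(Cl)C#C | starting material
3 | 1-bromo-4-methoxy-2-[(2-methylbut-3-yn-2-yl)oxy]benzene | COc1ccc(Br)c(OC(C)(C)C#C)c1 | intermediate
4 | 1-bromo-4-methoxy-2-[(2-methylbut-3-en-2-yl)oxy]benzene | COc1ccc(Br)c(OC(C)(C)C=C)c1 | intermediate
5 | 6-bromo-3-methoxy-2-(3-methylbut-2-en-1-yl)phenol | COc1ccc(Br)c(O)c1CC=C(C)C | intermediate
6 | 1-bromo-4-methoxy-2-(methoxymethoxy)-3-(3-methylbut-2-en-1-yl)benzene | COCOc1c(Br)ccc(OC)c1CC=C(C)C | intermediate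
7 | 2,4-dihydroxy-6-methoxybenzaldehyde | COc1cc(O)cc(O)c1C=O | starting material
8 | 2-hydroxy-6-methoxy-4-(methoxymethoxy)benzaldehyde | COCOc1cc(O)c(C=O)c(OC)c1 | intermediate
9 | 2-formyl-3-methoxy-5-(methoxymethoxy)phenyl 2,2-dimethylpropanoate | COCOc1cc(OC)c(C=O)c(OC(=O)C(C)(C)C)c1 | intermediate
10 | 2-(formyloxy)-3-methoxy-5-(methoxymethoxy)phenyl 2,2-dimethylpropanoate | COCOc1cc(OC)c(OC=O)c(OC(=O)C(C)(C)C)c1 | intermediate
11 | 2-hydroxy-3-methoxy-5-(methoxymethoxy)phenyl 2,2-dimethylpropanoate | COCOc1cc(OC)c(O)c(OC(=O)C(C)(C)C)c1 | intermediate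
12 | 3-methoxy-5-(methoxymethoxy)-2-[(trifluoromethanesulfonyl)oxy]phenyl 2,2-dimethylpropanoate | COc1cc(OCOC)cc(OC(=O)C(C)(C)C)c1OS(=O)(=O)C(F)(F)F | intermediate
13 | 2-ethenyl-4,4,5,5-tetramethyl-1,3,2-dioxaborolane (vinylboronic acid pinacol ester) | C=CB1OC(C)(C)C(C)(C)O1 | starting material
14 | [4-methoxy-2-(methoxymethoxy)-3-(3-methylbut-2-en-1-yl)phenyl]lithium | [Li]c1ccc(OC)c(CC=C(C)C)c1OCOC | intermediate
15 | lithium ethenyl[4-methoxy-2-(methoxymethoxy)-3-(3-methylbut-2-en-1-yl)phenyl](pinacolato)borate | [Li+].C=C[B-]1(c2ccc(OC)c(CC=C(C)C)c2OCOC)OC(C)(C)C(C)(C)O1 | intermediate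
16 | 3-methoxy-5-(methoxymethoxy)-2-{(2R)-2-[4-methoxy-2-(methoxymethoxy)-3-(3-methylbut-2-en-1-yl)phenyl]-2-(4,4,5,5-tetramethyl-1,3,2-dioxaborolan-2-yl)ethyl}phenyl 2,2-dimethylpropanoate | COc1cc(OCOC)cc(OC(=O)C(C)(C)C)c1C[C@H](c1ccc(OC)c(CC=C(C)C)c1OCOC)B1OC(C)(C)C(C)(C)O1 | intermediate
17 | lithium (chloromethyl)borate complex of 16 (chloromethyl added to boron, stereocentre unchanged, R) | [Li+].COc1cc(OCOC)cc(OC(=O)C(C)(C)C)c1C[C@H](c1ccc(OC)c(CC=C(C)C)c1OCOC)[B-]1(CCl)OC(C)(C)C(C)(C)O1 | intermediate
18 | 3-methoxy-5-(methoxymethoxy)-2-{(2R)-2-[4-methoxy-2-(methoxymethoxy)-3-(3-methylbut-2-en-1-yl)phenyl]-3-(4,4,5,5-tetramethyl-1,3,2-dioxaborolan-2-yl)propyl}phenyl 2,2-dimethylpropanoate | COc1cc(OCOC)cc(OC(=O)C(C)(C)C)c1C[C@H](c1ccc(OC)c(CC=C(C)C)c1OCOC)CB1OC(C)(C)C(C)(C)O1 | intermediate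
19 | 2-{(2R)-3-hydroxy-2-[4-methoxy-2-(methoxymethoxy)-3-(3-methylbut-2-en-1-yl)phenyl]propyl}-3-methoxy-5-(methoxymethoxy)phenyl 2,2-dimethylpropanoate | COc1cc(OCOC)cc(OC(=O)C(C)(C)C)c1C[C@H](c1ccc(OC)c(CC=C(C)C)c1OCOC)CO | intermediate
20 | 2-{(2R)-3-hydroxy-2-[4-methoxy-2-(methoxymethoxy)-3-(3-methylbut-2-en-1-yl)phenyl]propyl}-3-methoxy-5-(methoxymethoxy)phenol | COc1cc(OCOC)cc(O)c1C[C@H](c1ccc(OC)c(CC=C(C)C)c1OCOC)CO | intermediate
21 | (3R)-5-methoxy-7-(methoxymethoxy)-3-[4-methoxy-2-(methoxymethoxy)-3-(3-methylbut-2-en-1-yl)phenyl]-3,4-dihydro-2H-chromene | COc1cc(OCOC)cc2c1C[C@H](c1ccc(OC)c(CC=C(C)C)c1OCOC)CO2 | intermediate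
22 | (3R)-3-[2-hydroxy-4-methoxy-3-(3-methylbut-2-en-1-yl)phenyl]-5-methoxy-3,4-dihydro-2H-chromen-7-ol | COc1cc(O)cc2c1C[C@H](c1ccc(OC)c(CC=C(C)C)c1O)CO2 | target

## Step count and least certain steps

Total: 13 steps. Longest linear sequence: 9 steps (steps 1–4 or 5–8, then 9–13).

**Step 9 (key step).** The alkene of 15 may be captured slowly or not at all by an arylpalladium species that is substituted at both ortho positions, with a migrating aryl that carries an ortho acetal. Direct transmetalation or β-hydride elimination could then take over, and the enantioselectivity could fall short of that seen with unhindered partners.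

Fallback, from 6 and 9, returning at 19: an auxiliary-controlled enolate alkylation (Evans alkylation) forms C3–C4 instead. Bromide 6 is coupled with the Reformatsky reagent BrZnCH2CO2Et (Pd(dba)2, P(t-Bu)3, THF) to give ethyl 2-[4-methoxy-2-(methoxymethoxy)-3-(3-methylbut-2-en-1-yl)phenyl]acetate F1. Saponification (LiOH) gives 2-[4-methoxy-2-(methoxymethoxy)-3-(3-methylbut-2-en-1-yl)phenyl]acetic acid F2. This acid is attached through its mixed pivalic anhydride to lithiated (R)-4-benzyloxazolidin-2-one, giving (4R)-4-benzyl-3-{2-[4-methoxy-2-(methoxymethoxy)-3-(3-methylbut-2-en-1-yl)phenyl]acetyl}oxazolidin-2-one F3. In parallel, aldehyde 9 is reduced (NaBH4) to 2-(hydroxymethyl)-3-methoxy-5-(methoxymethoxy)phenyl 2,2-dimethylpropanoate F4 and converted (CBr4, PPh3) to 2-(bromomethyl)-3-methoxy-5-(methoxymethoxy)phenyl 2,2-dimethylpropanoate F5, which is used at once. Alkylation of the sodium enolate of the imide (NaN(SiMe3)2, THF, −78 °C) with this bromide should set C3 opposite the benzyl group of the auxiliary and give the (R)-configured alkylated imide F6. LiBH4 then removes the auxiliary to give alcohol 19, which is saponified as in the second stage of step 11 to 20.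

**Step 10.** Chloromethyllithium or n-BuLi may attack the aryl pivalate carbonyl in competition with complexation at a hindered secondary benzylic boronate, so homologation may stay incomplete. Partial loss of the pivalate alone would be harmless, since step 11 removes it anyway.

Fallback, from 16, returning at 20: the ester is exchanged for a silyl ether before the carbenoid is used. Methanolysis of 16 (K2CO3, MeOH) gives 3-methoxy-5-(methoxymethoxy)-2-{(2R)-2-[4-methoxy-2-(methoxymethoxy)-3-(3-methylbut-2-en-1-yl)phenyl]-2-(4,4,5,5-tetramethyl-1,3,2-dioxaborolan-2-yl)ethyl}phenol F7. Silylation (TBSCl, imidazole) gives its tert-butyldimethylsilyl ether F8. Matteson homologation as in step 10 gives the homologated silyl ether boronate F9. Alkaline peroxide oxidation, in which the basic medium (helped by Bu4NF if needed) also cleaves the aryl silyl ether, then leads to 20.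

**Step 7.** Aryl migration in the peracid step may be incomplete for an aldehyde flanked by two ortho substituents. Once the formate is cleaved in basic methanol, the pivaloyl group may move to the neighbouring phenoxide oxygen, which would exchange the positions of ester and triflate.

Fallback, from 8, returning at 11: the order of oxidation and acylation is reversed. Classical Dakin oxidation of the free salicylaldehyde 8 (H2O2, NaOH) gives 3-methoxy-5-(methoxymethoxy)benzene-1,2-diol F10. Kinetic monoacylation at the less hindered hydroxyl (PivCl, pyridine, CH2Cl2, −40 °C), under conditions that form no phenoxide, then gives 11.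

**Step 13.** Under protic acid the liberated 2'-OH may add to the protonated prenyl alkene, or methanol may add to it, before the hindered 2'-acetal is fully cleaved.

Fallback, from 21, returning at 22: the Brønsted acid is replaced by silyl transfer. Me3SiOSO2CF3 with 2,2'-bipyridyl in CH2Cl2 at 0 °C converts both aryl acetals into silyl ethers, giving (3R)-5-methoxy-7-(trimethylsilyloxy)-3-[4-methoxy-3-(3-methylbut-2-en-1-yl)-2-(trimethylsilyloxy)phenyl]-3,4-dihydro-2H-chromene F11. Addition of water hydrolyses this bis(silyl ether) to 22 under essentially neutral conditions.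

## Further compounds

F1 | step 9 | ethyl 2-[4-methoxy-2-(methoxymethoxy)-3-(3-methylbut-2-en-1-yl)phenyl]acetate | CCOC(=O)Cc1ccc(OC)c(CC=C(C)C)c1OCOC
F2 | step 9 | 2-[4-methoxy-2-(methoxymethoxy)-3-(3-methylbut-2-en-1-yl)phenyl]acetic acid | OC(=O)Cc1ccc(OC)c(CC=C(C)C)c1OCOC
F3 | step 9 | (4R)-4-benzyl-3-{2-[4-methoxy-2-(methoxymethoxy)-3-(3-methylbut-2-en-1-yl)phenyl]acetyl}oxazolidin-2-one | O=C(Cc1ccc(OC)c(CC=C(C)C)c1OCOC)N1[C@H](Cc2ccccc2)COC1=O
F4 | step 9 | 2-(hydroxymethyl)-3-methoxy-5-(methoxymethoxy)phenyl 2,2-dimethylpropanoate | COCOc1cc(OC)c(CO)c(OC(=O)C(C)(C)C)c1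
F5 | step 9 | 2-(bromomethyl)-3-methoxy-5-(methoxymethoxy)phenyl 2,2-dimethylpropanoate | COCOc1cc(OC)c(CBr)c(OC(=O)C(C)(C)C)c1
F6 | step 9 | 2-{(2R)-3-[(4R)-4-benzyl-2-oxooxazolidin-3-yl]-2-[4-methoxy-2-(methoxymethoxy)-3-(3-methylbut-2-en-1-yl)phenyl]-3-oxopropyl}-3-methoxy-5-(methoxymethoxy)phenyl 2,2-dimethylpropanoate | COc1cc(OCOC)cc(OC(=O)C(C)(C)C)c1C[C@H](c1ccc(OC)c(CC=C(C)C)c1OCOC)C(=O)N1[C@H](Cc2ccccc2)COC1=O
F7 | step 10 | 3-methoxy-5-(methoxymethoxy)-2-{(2R)-2-[4-methoxy-2-(methoxymethoxy)-3-(3-methylbut-2-en-1-yl)phenyl]-2-(4,4,5,5-tetramethyl-1,3,2-dioxaborolan-2-yl)ethyl}phenol | COc1cc(OCOC)cc(O)c1C[C@H](c1ccc(OC)c(CC=C(C)C)c1OCOC)B1OC(C)(C)C(C)(C)O1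
F8 | step 10 | tert-butyl{3-methoxy-5-(methoxymethoxy)-2-[(2R)-2-[4-methoxy-2-(methoxymethoxy)-3-(3-methylbut-2-en-1-yl)phenyl]-2-(4,4,5,5-tetramethyl-1,3,2-dioxaborolan-2-yl)ethyl]phenoxy}dimethylsilane | COc1cc(OCOC)cc(O[Si](C)(C)C(C)(C)C)c1C[C@H](c1ccc(OC)c(CC=C(C)C)c1OCOC)B1OC(C)(C)C(C)(C)O1
F9 | step 10 | tert-butyl{3-methoxy-5-(methoxymethoxy)-2-[(2R)-2-[4-methoxy-2-(methoxymethoxy)-3-(3-methylbut-2-en-1-yl)phenyl]-3-(4,4,5,5-tetramethyl-1,3,2-dioxaborolan-2-yl)propyl]phenoxy}dimethylsilane | COc1cc(OCOC)cc(O[Si](C)(C)C(C)(C)C)c1C[C@H](c1ccc(OC)c(CC=C(C)C)c1OCOC)CB1OC(C)(C)C(C)(C)O1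
F10 | step 7 | 3-methoxy-5-(methoxymethoxy)benzene-1,2-diol | COCOc1cc(O)c(O)c(OC)c1
F11 | step 13 | (3R)-5-methoxy-7-(trimethylsilyloxy)-3-[4-methoxy-3-(3-methylbut-2-en-1-yl)-2-(trimethylsilyloxy)phenyl]-3,4-dihydro-2H-chromene | COc1cc(O[Si](C)(C)C)cc2c1C[C@H](c1ccc(OC)c(CC=C(C)C)c1O[Si](C)(C)C)CO2
A1 | alternative 1 | (3R)-7-(tert-butyldimethylsilyloxy)-3-[2-hydroxy-4-methoxy-3-(3-methylbut-2-en-1-yl)phenyl]-5-methoxy-3,4-dihydro-2H-chromene | COc1cc(O[Si](C)(C)C(C)(C)C)cc2c1C[C@H](c1ccc(OC)c(CC=C(C)C)c1O)CO2
A2 | alternative 1 | (E)-4-[(3R)-7-(tert-butyldimethylsilyloxy)-5-methoxy-3,4-dihydro-2H-chromen-3-yl]-1-diazobut-3-en-2-one | COc1cc(O[Si](C)(C)C(C)(C)C)cc2c1C[C@H](/C=C/C(=O)C=[N+]=[N-])CO2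
A3 | alternative 1 | 1-methoxy-5-methylhex-4-en-1-yne | COC#CCC=C(C)C
A4 | alternative 2 | 7-(benzyloxy)-5-methoxy-3-[4-methoxy-2-(methoxymethoxy)phenyl]-2H-chromene | COc1cc(OCc3ccccc3)cc2c1C=C(c1ccc(OC)cc1OCOC)CO2
A5 | alternative 2 | 2-[4-methoxy-2-(methoxymethoxy)phenyl]prop-2-enal | C=C(C=O)c1ccc(OC)cc1OCOC
A6 | alternative 2 | 4-(benzyloxy)-2-methoxy-6-(trimethylsilyl)phenyl trifluoromethanesulfonate | COc1cc(OCc2ccccc2)cc([Si](C)(C)C)c1OS(=O)(=O)C(F)(F)F
A7 | alternative 3 | [(3R)-5-methoxy-7-(methoxymethoxy)-3-[4-methoxy-2-(methoxymethoxy)-3-(3-methylbut-2-en-1-yl)phenyl]-3,4-dihydro-2H-chromen-3-yl]methanol | COc1cc(OCOC)cc2c1C[C@](CO)(c1ccc(OC)c(CC=C(C)C)c1OCOC)CO2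
A8 | alternative 3 | 3-methoxy-5-(methoxymethoxy)-2-({3-[4-methoxy-2-(methoxymethoxy)-3-(3-methylbut-2-en-1-yl)phenyl]oxetan-3-yl}methyl)phenol | COc1cc(OCOC)cc(O)c1CC1(c2ccc(OC)c(CC=C(C)C)c2OCOC)COC1
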